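Cuts: the five phenols are masked as methyl ethers and the CH2–CH2 bridge is traced back to an alkyne. The alkyne is cut at both ends (central-ring C1–Cα and Cβ–aryl), and the ArCH2–C2 and ArCH2–C6 bonds are cut last.
Enabling feature: C1 of the central ring is meta to the oxygens on C3 and C5, para to C4–H and wedged between the benzylated C2 and C6, so neither electrophilic substitution nor directed metalation reaches it. It is, however, the hydroxyl carbon of a phloroglucinol-type phenol, whose oxygen first steers both benzyl groups to its ortho carbons and then leaves as triflate.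
Forward order: no ring is built, since all four benzene rings are bought. 3,5-Dimethoxyphenol is C-benzylated at C2 and then C6 with 4-methoxybenzyl chloride and O-triflated. Propiolic acid then forms Cβ–aryl with 4-iodoanisole and C1–Cα with the triflate (loss of CO2) in one pot, followed by saturation of the alkyne and fivefold O-demethylation.
Stereochemistry: the target has no stereocentre, no stereogenic double bond and no stable axis, so nothing has to be set or preserved.

Key step: step 4

Remark on the chemistry: the target SMILES carries no stereodescriptor and the molecule has no stereogenic unit. It is therefore achiral, and the compound drawn is its only stereoisomer.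
Locants used throughout:
- C1 is the central-ring carbon that ends up carrying the bridge (the hydroxyl carbon in the phenol precursors).
- C2 and C6 are benzylated, C3 and C5 are oxygenated, and C4 is C–H.
- Cα is the bridge carbon on C1, and Cβ is the bridge carbon on the 4-oxygenated phenyl ring.

Step 1
Reactants: 1 3,5-dimethoxyphenol; 2 4-methoxybenzyl chloride
Product: 4 3,5-dimethoxy-2-(4-methoxybenzyl)phenol, via sodium 3,5-dimethoxyphenoxide 3 (not isolated)
Conditions: NaH (1.05 equiv), PhMe, 0 °C → rt; then 2 (1.0 equiv), 110 °C
Reagents that add atoms: none
Why: Heterogeneous ortho-C-alkylation of a sodium phenoxide: in toluene the phenoxide oxygen is buried in tight ion-pair aggregates and the sodium ion pulls on the chloride of the reactive benzylic halide within a six-membered array, so the new bond should form at the ortho carbon C2 (equivalent to C6) rather than at oxygen or at the remote C4, and tautomerisation then restores the phenol.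

Step 2
Reactants: 4 3,5-dimethoxy-2-(4-methoxybenzyl)phenol; 2 4-methoxybenzyl chloride
Product: 6 3,5-dimethoxy-2,6-bis(4-methoxybenzyl)phenol, via sodium 3,5-dimethoxy-2-(4-methoxybenzyl)phenoxide 5 (not isolated)
Conditions: NaH (1.1 equiv), PhMe, rt; then 2 (1.1 equiv), 110 °C
Reagents that add atoms: none
Why: The same heterogeneous phenoxide ortho-C-benzylation is repeated, now at C6, the only ortho carbon that still carries a hydrogen and can therefore rearomatise after attack, while C4 again lies beyond the reach of the sodium-bound electrophile.

Step 3
Reactants: 6 3,5-dimethoxy-2,6-bis(4-methoxybenzyl)phenol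
Product: 7 3,5-dimethoxy-2,6-bis(4-methoxybenzyl)phenyl trifluoromethanesulfonate
Conditions: Tf2O (1.3 equiv), pyridine (3 equiv), CH2Cl2, 0 °C → rt
Reagents that add atoms: trifluoromethanesulfonic anhydride (Tf2O), O=S(=O)(OS(=O)(=O)C(F)(F)F)C(F)(F)F
Why: O-Sulfonylation of a phenol with triflic anhydride and pyridine is routine even for 2,6-dialkylphenols, and 6 offers no other nucleophilic site that competes at 0 °C.

Step 4
Reactants: 7 3,5-dimethoxy-2,6-bis(4-methoxybenzyl)phenyl trifluoromethanesulfonate; 8 propiolic acid; 9 4-iodoanisole
Product: 11 1,5-dimethoxy-2,4-bis(4-methoxybenzyl)-3-[(4-methoxyphenyl)ethynyl]benzene, via 3-(4-methoxyphenyl)propiolic acid 10 (not isolated)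
Conditions: 8 (1.4 equiv), 9 (1.3 equiv), PdCl2(MeCN)2 (5 mol%), XPhos (12 mol%), DBU (3.0 equiv), DMSO, Ar, 30 °C until 9 is consumed; then 7 (1.0 equiv), 100 °C
Reagents that add atoms: none
Why: In the cool stage Pd(0)/XPhos inserts into the C–I bond of 9, the DBU salt of 8 is palladated at its acidic terminal C–H and reductive elimination forms the Cβ–aryl bond (copper-free Sonogashira, i.e. Heck–Cassar coupling), the carboxylate surviving because alkynoates do not lose CO2 at 30 °C. Once 7 is added and the mixture is heated, Pd(0) inserts into the C1–O bond of the triflate, the weakly bound triflate ion is displaced by the carboxylate of 10, CO2 is extruded to give an aryl(alkynyl)palladium(II) complex, and reductive elimination forms the C1–Cα bond of 11. The closest known reaction type is the one-pot Sonogashira/decarboxylative coupling of propiolic acid with an aryl iodide and then a second aryl halide or sulfonate, which gives unsymmetrical diarylalkynes, and the bulky biaryl phosphine belongs to the ligand class established for alkynylation of sluggish aryl chlorides and sulfonates. No ring closes and no stereocentre arises. The selectivity needed is the order in which the two electrophiles are engaged, and it is secured by the much faster oxidative addition of the unhindered iodide, by a slight excess of 8 over 9 so that no iodide survives the cool stage, and by adding 7 only before heating. The substrate helps in three ways: the linear alkynyl ligand is the slimmest carbon nucleophile that can sit between the two ortho benzyl groups, the methoxy groups are meta to C1 and so do not strengthen the C1–O bond by resonance, and the carboxylate releases the alkynyl unit slowly, which keeps alkyne oligomerisation down while the hindered triflate reacts.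

Step 5
Reactants: 11 1,5-dimethoxy-2,4-bis(4-methoxybenzyl)-3-[(4-methoxyphenyl)ethynyl]benzene
Product: 12 1,5-dimethoxy-2,4-bis(4-methoxybenzyl)-3-[2-(4-methoxyphenyl)ethyl]benzene
Conditions: H2 (4 bar), 10% Pd/C, EtOAc–MeOH, 40 °C
Reagents that add atoms: none
Why: Heterogeneous catalytic hydrogenation adds two equivalents of hydrogen to the diarylalkyne, while aryl methyl ethers and the C–C bonds of the diarylmethane units are inert to Pd/C, and slight pressure with gentle warming allows for the crowding next to C1.

Step 6
Reactants: 12 1,5-dimethoxy-2,4-bis(4-methoxybenzyl)-3-[2-(4-methoxyphenyl)ethyl]benzene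
Product: 13 4,6-bis(4-hydroxybenzyl)-5-[2-(4-hydroxyphenyl)ethyl]benzene-1,3-diol (CNP0326726.0)
Conditions: BBr3 (8 equiv), CH2Cl2, −78 °C → rt; then H2O, 0 °C
Reagents that add atoms: none
Why: Lewis-acid ether cleavage with boron tribromide (boron binds each ether oxygen, bromide attacks the methyl carbon in an SN2 step and the aqueous quench frees the phenols) is the standard global demethylation for methoxylated bibenzyls and diarylmethanes, and the low temperature together with a cold quench guards against acid-induced migration of the electron-rich benzyl groups.

Compound list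
1 | 3,5-dimethoxyphenol | COc1cc(O)cc(OC)c1 | starting material
2 | 4-methoxybenzyl chloride | COc1ccc(CCl)cc1 | starting material
3 | sodium 3,5-dimethoxyphenoxide | COc1cc([O-])cc(OC)c1.[Na+] | intermediate
4 | 3,5-dimethoxy-2-(4-methoxybenzyl)phenol | COc1ccc(Cc2c(O)cc(OC)cc2OC)cc1 | intermediate
5 | sodium 3,5-dimethoxy-2-(4-methoxybenzyl)phenoxide | COc1ccc(Cc2c([O-])cc(OC)cc2OC)cc1.[Na+] | intermediate
6 | 3,5-dimethoxy-2,6-bis(4-methoxybenzyl)phenol | COc1ccc(Cc2c(O)c(Cc3ccc(OC)cc3)c(OC)cc2OC)cc1 | intermediate
7 | 3,5-dimethoxy-2,6-bis(4-methoxybenzyl)phenyl trifluoromethanesulfonate | COc1cc(OC)c(Cc2ccc(OC)cc2)c(OS(=O)(=O)C(F)(F)F)c1Cc1ccc(OC)cc1 | intermediate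
8 | propiolic acid | C#CC(=O)O | starting material
9 | 4-iodoanisole | COc1ccc(I)cc1 | starting material
10 | 3-(4-methoxyphenyl)propiolic acid (present in the flask as its DBU salt) | COc1ccc(C#CC(=O)O)cc1 | intermediate
11 | 1,5-dimethoxy-2,4-bis(4-methoxybenzyl)-3-[(4-methoxyphenyl)ethynyl]benzene | COc1ccc(C#Cc2c(Cc3ccc(OC)cc3)c(OC)cc(OC)c2Cc2ccc(OC)cc2)cc1 | intermediate
12 | 1,5-dimethoxy-2,4-bis(4-methoxybenzyl)-3-[2-(4-methoxyphenyl)ethyl]benzene | COc1ccc(CCc2c(Cc3ccc(OC)cc3)c(OC)cc(OC)c2Cc2ccc(OC)cc2)cc1 | intermediate
13 | 4,6-bis(4-hydroxybenzyl)-5-[2-(4-hydroxyphenyl)ethyl]benzene-1,3-diol (achiral) | Oc1ccc(CCc2c(Cc3ccc(O)cc3)c(O)cc(O)c2Cc2ccc(O)cc2)cc1 | target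

Total step count: 6. Longest linear sequence: 6 steps (1 → 4 → 6 → 7 → 11 → 12 → 13). Compounds 2, 8 and 9 enter as purchased materials.

Steps most likely to fail

Step 4 (key step). At the temperature needed for loss of CO2, two side processes may outrun the slow oxidative addition and ligand exchange at the crowded C1. One is base-induced S–O cleavage of the sulfonate. The other is protodecarboxylation of the alkynyl partner followed by its oligomerisation. In the fallback the two bond formations are separated, and the alkynyl nucleophile is pre-formed as a stoichiometric organozinc, so the coupling at C1 runs without amine base or carboxylate. It sets out from 10, this time isolated by acidification after the cool stage, and from 7. Copper-catalysed protodecarboxylation of 10 (CuCl cat., Et3N, MeCN, 60 °C) should give 4-ethynylanisole F1. Deprotonation with n-BuLi (THF, −78 °C) should give lithium (4-methoxyphenyl)acetylide F2, and transmetalation with ZnCl2 should give [(4-methoxyphenyl)ethynyl]zinc chloride F3. Negishi coupling of the zinc reagent with 7 (Pd2(dba)3, XPhos, THF, 65 °C) comes back to the route at 11.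

Step 2. One ortho carbon is already blocked and the phenoxide is more crowded. O-alkylation, attack at C4 and ipso-attack at C2 without rearomatisation may therefore compete with attack at C6. In the fallback the new carbon is delivered inside a magnesium chelate as the smallest possible electrophile, and the aryl ring is attached afterwards. It sets out from 4. Magnesium-mediated ortho-formylation (Casnati–Skattebøl conditions: MgCl2, Et3N, paraformaldehyde, MeCN, reflux) is specific for the free ortho position and should give 2-hydroxy-4,6-dimethoxy-3-(4-methoxybenzyl)benzaldehyde F4. Addition of 4-methoxyphenylmagnesium bromide (2.2 equiv, THF, 0 °C) should give racemic 2-[hydroxy(4-methoxyphenyl)methyl]-3,5-dimethoxy-6-(4-methoxybenzyl)phenol F5. Ionic hydrogenation of the doubly activated benzylic alcohol (Et3SiH, TFA, CH2Cl2, 0 °C) comes back to the route at 6.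

Step 1. Three processes may erode the ortho mono-selectivity: O-benzylation, attack at C4 through a free 4-methoxybenzyl cation (an undirected Friedel–Crafts pathway), and proton exchange followed by a second alkylation. In the fallback the electrophile is tethered to the phenol oxygen through boron, so the C–C bond can only form ortho. It sets out from 1. Condensation with 4-methoxybenzaldehyde and phenylboronic acid (cat. propionic acid, PhMe, Dean–Stark reflux; boronic-acid-templated ortho-hydroxyalkylation) should give racemic 5,7-dimethoxy-4-(4-methoxyphenyl)-2-phenyl-4H-1,3,2-benzodioxaborinine F6. Ionic reduction of its benzylic C–O bond (Et3SiH, TFA, CH2Cl2, 0 °C) with aqueous work-up comes back to the route at 4.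

Further compounds
F1 | step 4 | 4-ethynylanisole | C#Cc1ccc(OC)cc1
F2 | step 4 | lithium (4-methoxyphenyl)acetylide | [Li]C#Cc1ccc(OC)cc1
F3 | step 4 | [(4-methoxyphenyl)ethynyl]zinc chloride | Cl[Zn]C#Cc1ccc(OC)cc1
F4 | step 2 | 2-hydroxy-4,6-dimethoxy-3-(4-methoxybenzyl)benzaldehyde | COc1ccc(Cc2c(O)c(C=O)c(OC)cc2OC)cc1
F5 | step 2 | 2-[hydroxy(4-methoxyphenyl)methyl]-3,5-dimethoxy-6-(4-methoxybenzyl)phenol (racemic) | COc1ccc(Cc2c(O)c(C(O)c3ccc(OC)cc3)c(OC)cc2OC)cc1
F6 | step 1 | 5,7-dimethoxy-4-(4-methoxyphenyl)-2-phenyl-4H-1,3,2-benzodioxaborinine (racemic) | COc1ccc(cc1)C1OB(c2ccccc2)Oc2cc(OC)cc(OC)c12
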